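**Retrosynthetic overview**
- The target is reached by radical removal of a bridgehead bromine from its C1-bromo analogue; the bromine is a temporary blocking group that fixes which face the lactone bridge closes on.
- The lactone bridge (last ring formed) comes from a dealkylative acetal-lactonisation of a 1-bromo-2,5-dioxocycloheptene tert-butyl ester.
- That cycloheptenedione comes from reductive opening of the oxygen bridge of an 8-oxabicyclo[3.2.1]octenone, with bromination of the resulting enolate.
- The oxabicycle comes from a one-flask carbonyl-ylide formation and cycloaddition of a (Z)-diazo keto diester with (E)-isoelemicin: the pyran ring and the seven-membered carbocycle form together, setting the aryl/methyl pair and the absolute configuration.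
- The diazo diester comes from allylmaleic anhydride (Stille coupling, methanolysis, acylation of tert-butyl diazoacetate); isoelemicin comes from a Suzuki coupling.

Assumption: the sense of induction of the chiral dirhodium catalyst is taken as drawn (its mirror-image catalyst is used if it proves opposite), and (E)-isoelemicin is made rather than bought.

**Step 1**
Reactants: 1 3-bromofuran-2,5-dione; 2 tributyl(prop-2-en-1-yl)stannane
Product: 3 3-(prop-2-en-1-yl)furan-2,5-dione
Conditions: Pd(PPh3)4 (5 mol %), toluene, 80 °C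
Reagents that add atoms: none
Why: Stille coupling, in which zerovalent palladium inserts into the vinylic C–Br bond and the allyl group is transferred from tin; no stereocentre is formed and the ring keeps the two carbonyls cis.

**Step 2**
Reactants: 3 3-(prop-2-en-1-yl)furan-2,5-dione
Product: 4 (2Z)-4-methoxy-4-oxo-2-(prop-2-en-1-yl)but-2-enoic acid
Conditions: MeOH, 0 °C to rt; minor regioisomer removed by crystallisation
Reagents that add atoms: methanol, CO
Why: Nucleophilic anhydride opening, in which methanol attacks the less hindered carbonyl (next to the unsubstituted alkene carbon), leaving the free acid on the allyl-bearing carbon and keeping the (Z)-geometry needed in step 5.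

**Step 3**
Reactants: 4 (2Z)-4-methoxy-4-oxo-2-(prop-2-en-1-yl)but-2-enoic acid; 5 tert-butyl diazoacetate
Product: 8 6-tert-butyl 1-methyl (2Z)-5-diazo-4-oxo-3-(prop-2-en-1-yl)hex-2-enedioate, via acid chloride 6 (not isolated), via lithio diazo ester 7 (not isolated)
Conditions: (COCl)2, DMF (cat.), CH2Cl2, 0 °C, then evaporate; separately 5, LiN(iPr)2, THF, −78 °C; combine at −78 °C
Reagents that add atoms: none
Why: C-acylation of a lithiated diazo ester by an acid chloride, run cold so that the (Z)-alkene does not isomerise; no stereocentre is formed.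

**Step 4**
Reactants: 9 5-bromo-1,2,3-trimethoxybenzene; 10 [(1E)-prop-1-en-1-yl]boronic acid
Product: 11 1,2,3-trimethoxy-5-[(1E)-prop-1-en-1-yl]benzene ((E)-isoelemicin)
Conditions: Pd(dppf)Cl2 (3 mol %), K2CO3, dioxane/H2O, 80 °C
Reagents that add atoms: none
Why: Suzuki–Miyaura coupling, which transfers the propenyl group with retention of the (E)-geometry.

**Step 5**
Reactants: 8 6-tert-butyl 1-methyl (2Z)-5-diazo-4-oxo-3-(prop-2-en-1-yl)hex-2-enedioate; 11 1,2,3-trimethoxy-5-[(1E)-prop-1-en-1-yl]benzene
Product: 13 tert-butyl (1R,5S,6R,7S)-5-methoxy-6-methyl-2-oxo-3-(prop-2-en-1-yl)-7-(3,4,5-trimethoxyphenyl)-8-oxabicyclo[3.2.1]oct-3-ene-1-carboxylate, via pyrylium olate ylide 12 (not isolated)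
Conditions: Rh2(S-TCPTTL)4 [dirhodium tetrakis(N-tetrachlorophthaloyl-(S)-tert-leucinate)] (2 mol %), 11 (3 equiv), PhCF3, slow addition of 8, 23 to 40 °C
Reagents that add atoms: none
Why: Tandem carbonyl-ylide formation and 1,3-dipolar cycloaddition (formal [5+2]), in which the divalent rhodium carbenoid is captured by the cis ester carbonyl to give the six-membered ylide and this adds across the alkene, so two rings form in one operation; the nucleophilic CHMe carbon bonds to the methoxy-bearing terminus and the benzylic carbon to the ester-bearing terminus, suprafacial addition to the (E)-alkene makes methyl and aryl trans, the chiral carboxylate ligands choose the face, and by analogy with styrene additions to such ylides the aryl group is expected syn to the oxygen bridge (only the C6/C7 pair and its absolute sense are carried on, since C1 and C5 are erased in step 6).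

**Step 6**
Reactants: 13 tert-butyl (1R,5S,6R,7S)-5-methoxy-6-methyl-2-oxo-3-(prop-2-en-1-yl)-7-(3,4,5-trimethoxyphenyl)-8-oxabicyclo[3.2.1]oct-3-ene-1-carboxylate
Product: 15 tert-butyl (1S,6R,7S)-1-bromo-6-methyl-2,5-dioxo-3-(prop-2-en-1-yl)-7-(3,4,5-trimethoxyphenyl)cyclohept-3-ene-1-carboxylate, via samarium enolate 14 (not isolated)
Conditions: SmI2 (2.1 equiv), THF, −78 °C; then N-bromosuccinimide, −78 to −40 °C; aqueous work-up
Reagents that add atoms: N-bromosuccinimide, O=C1CCC(=O)N1Br
Why: Reductive cleavage of the α-alkoxy ketone C1–O bond by divalent samarium (ketyl, then β-elimination) opens the oxygen bridge, the hemiketal left at C5 loses methoxide to give the ketone, and the β-keto ester enolate is brominated trans to the neighbouring aryl group, which sets C1 as a quaternary centre that cannot epimerise and places the ester cis to the aryl group (the C1 epimer, if formed, is separated here).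

**Step 7**
Reactants: 15 tert-butyl (1S,6R,7S)-1-bromo-6-methyl-2,5-dioxo-3-(prop-2-en-1-yl)-7-(3,4,5-trimethoxyphenyl)cyclohept-3-ene-1-carboxylate
Product: 16 (1S,5S,8S,9R)-1-bromo-5-methoxy-9-methyl-3-(prop-2-en-1-yl)-8-(3,4,5-trimethoxyphenyl)-6-oxabicyclo[3.2.2]non-3-ene-2,7-dione
Conditions: Me3SiOTf (0.2 equiv), MeOSiMe3 (1.5 equiv), CH2Cl2, −78 to −20 °C
Reagents that add atoms: methoxytrimethylsilane, CO[Si](C)(C)C
Why: Proposed new method: Me3SiOTf/MeOSiMe3 turns the C5 ketone into a methoxy oxocarbenium ion (as in Noyori acetalisation), the carbonyl oxygen of the tert-butyl ester attacks it through a six-membered transition state and loses isobutene (as tert-butyl esters do toward cations in halolactonisation), and because the ester on the fixed C1 centre is cis to the aryl group the lactone bridge can only form on the aryl face, which also fixes C5 while the methyl group stays trans to aryl.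

**Step 8**
Reactants: 16 (1S,5S,8S,9R)-1-bromo-5-methoxy-9-methyl-3-(prop-2-en-1-yl)-8-(3,4,5-trimethoxyphenyl)-6-oxabicyclo[3.2.2]non-3-ene-2,7-dione
Product: 17 (1R,5S,8R,9R)-5-methoxy-9-methyl-3-(prop-2-en-1-yl)-8-(3,4,5-trimethoxyphenyl)-6-oxabicyclo[3.2.2]non-3-ene-2,7-dione
Conditions: Bu3SnH, AIBN (cat.), benzene, 80 °C
Reagents that add atoms: none
Why: Radical dehalogenation, in which the bridgehead radical takes a hydrogen atom from the tin hydride; C1 is a bridgehead, so its configuration is dictated by the bicycle and no other centre is touched.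

**Compound list**
1 | 3-bromofuran-2,5-dione (bromomaleic anhydride) | O=C1OC(=O)C(Br)=C1 | starting material
2 | tributyl(prop-2-en-1-yl)stannane | C=CC[Sn](CCCC)(CCCC)CCCC | starting material
3 | 3-(prop-2-en-1-yl)furan-2,5-dione | C=CCC1=CC(=O)OC1=O | intermediate
4 | (2Z)-4-methoxy-4-oxo-2-(prop-2-en-1-yl)but-2-enoic acid | COC(=O)/C=C(/CC=C)C(=O)O | intermediate
5 | tert-butyl diazoacetate | CC(C)(C)OC(=O)C=[N+]=[N-] | starting material
6 | methyl (2Z)-3-(chlorocarbonyl)hexa-2,5-dienoate | COC(=O)/C=C(/CC=C)C(Cl)=O | intermediate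
7 | tert-butyl diazo(lithio)acetate | [Li]C(=[N+]=[N-])C(=O)OC(C)(C)C | intermediate
8 | 6-tert-butyl 1-methyl (2Z)-5-diazo-4-oxo-3-(prop-2-en-1-yl)hex-2-enedioate | COC(=O)/C=C(/CC=C)C(=O)C(=[N+]=[N-])C(=O)OC(C)(C)C | intermediate
9 | 5-bromo-1,2,3-trimethoxybenzene | COc1cc(Br)cc(OC)c1OC | starting material
10 | [(1E)-prop-1-en-1-yl]boronic acid | C/C=C/B(O)O | starting material
11 | 1,2,3-trimethoxy-5-[(1E)-prop-1-en-1-yl]benzene | C/C=C/c1cc(OC)c(OC)c(OC)c1 | intermediate
12 | 2-(tert-butoxycarbonyl)-6-methoxy-4-(prop-2-en-1-yl)pyrylium-3-olate | COc1cc(CC=C)c([O-])c(C(=O)OC(C)(C)C)[o+]1 | intermediate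
13 | tert-butyl (1R,5S,6R,7S)-5-methoxy-6-methyl-2-oxo-3-(prop-2-en-1-yl)-7-(3,4,5-trimethoxyphenyl)-8-oxabicyclo[3.2.1]oct-3-ene-1-carboxylate (aryl syn to the oxygen bridge, methyl anti) | C=CCC1=C[C@@]2(OC)O[C@@](C(=O)OC(C)(C)C)(C1=O)[C@H](c1cc(OC)c(OC)c(OC)c1)[C@H]2C | intermediate
14 | tert-butyl (6R,7S)-2-[(diiodosamarium)oxy]-6-methyl-5-oxo-3-(prop-2-en-1-yl)-7-(3,4,5-trimethoxyphenyl)cyclohepta-1,3-diene-1-carboxylate | C=CCC1=CC(=O)[C@H](C)[C@@H](c2cc(OC)c(OC)c(OC)c2)C(C(=O)OC(C)(C)C)=C1O[Sm](I)I | intermediate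
15 | tert-butyl (1S,6R,7S)-1-bromo-6-methyl-2,5-dioxo-3-(prop-2-en-1-yl)-7-(3,4,5-trimethoxyphenyl)cyclohept-3-ene-1-carboxylate (Br trans to aryl, ester cis to aryl, methyl trans to aryl) | C=CCC1=CC(=O)[C@H](C)[C@@H](c2cc(OC)c(OC)c(OC)c2)[C@@](Br)(C(=O)OC(C)(C)C)C1=O | intermediate
16 | (1S,5S,8S,9R)-1-bromo-5-methoxy-9-methyl-3-(prop-2-en-1-yl)-8-(3,4,5-trimethoxyphenyl)-6-oxabicyclo[3.2.2]non-3-ene-2,7-dione | C=CCC1=C[C@@]2(OC)OC(=O)[C@@](Br)(C1=O)[C@H](c1cc(OC)c(OC)c(OC)c1)[C@H]2C | intermediate
17 | (1R,5S,8R,9R)-5-methoxy-9-methyl-3-(prop-2-en-1-yl)-8-(3,4,5-trimethoxyphenyl)-6-oxabicyclo[3.2.2]non-3-ene-2,7-dione (aryl syn to the lactone bridge, methyl syn to the enone bridge) | C=CCC1=C[C@@]2(OC)OC(=O)[C@@H](C1=O)[C@H](c1cc(OC)c(OC)c(OC)c1)[C@H]2C | target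

**Totals**
Total steps: 8. Longest linear sequence: 7 (steps 1, 2, 3, 5, 6, 7, 8; step 4 is a one-step side branch).

**Three steps most likely to fail, with fallbacks**

Step 5. The carbenoid may cyclopropanate the allyl group instead of forming the ylide, the 1,2-disubstituted alkene may be a slow dipolarophile, and the enantioselectivity with this aromatic-type ylide is unproven. The fallback puts the allyl group on after the cycloaddition; it sets out from 5 (as 7) and 11 and comes back to the route at 13. Commercial monomethyl maleate is converted with oxalyl chloride into methyl (2Z)-4-chloro-4-oxobut-2-enoate F1. F1 acylates 7 to give 6-tert-butyl 1-methyl (2Z)-5-diazo-4-oxohex-2-enedioate F2. F2 and 11 under the conditions of step 5 give tert-butyl (1R,5R,6R,7S)-5-methoxy-6-methyl-2-oxo-7-(3,4,5-trimethoxyphenyl)-8-oxabicyclo[3.2.1]oct-3-ene-1-carboxylate F3. Iodine and pyridine iodinate the enone α-carbon to give tert-butyl (1R,5S,6R,7S)-3-iodo-5-methoxy-6-methyl-2-oxo-7-(3,4,5-trimethoxyphenyl)-8-oxabicyclo[3.2.1]oct-3-ene-1-carboxylate F4. Stille coupling of F4 with 2 [Pd2(dba)3, AsPh3] gives 13.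

Step 6. The ene-dione freed when the hemiketal collapses can be over-reduced by samarium diiodide, and trapping the samarium enolate with the brominating agent in the same flask may be unclean. The fallback separates reduction from bromination and never exposes a free ene-dione to the reductant; it sets out from 13 and comes back at 15. The reduction is run with Me3SiCl present, so both oxygen anions are silylated and tert-butyl (5S,6R,7S)-5-methoxy-6-methyl-3-(prop-2-en-1-yl)-7-(3,4,5-trimethoxyphenyl)-2,5-bis[(trimethylsilyl)oxy]cyclohepta-1,3-diene-1-carboxylate F5 is isolated. N-Bromosuccinimide then brominates the silyl enol ether of F5 trans to the aryl group, and aqueous work-up frees the C5 ketone to give 15.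

Step 7. The one-flask acetalisation and dealkylative lactonisation at a crowded quaternary centre is new and may stop at the dimethyl ketal or give the open methyl ester. The fallback goes through the free acid and a classical pseudo-ester formation; it sets out from 15 and comes back at 16. CF3CO2H in CH2Cl2 at 0 °C cleaves the tert-butyl ester to (1S,6R,7S)-1-bromo-6-methyl-2,5-dioxo-3-(prop-2-en-1-yl)-7-(3,4,5-trimethoxyphenyl)cyclohept-3-ene-1-carboxylic acid F6, which is used at once because β-keto acids decarboxylate. HC(OMe)3, MeOH and camphorsulfonic acid then close F6 to the methoxy lactone 16, again only on the aryl face because C1 is fixed.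

Further compounds
F1 | step 5 | methyl (2Z)-4-chloro-4-oxobut-2-enoate | COC(=O)/C=C\C(Cl)=O
F2 | step 5 | 6-tert-butyl 1-methyl (2Z)-5-diazo-4-oxohex-2-enedioate | COC(=O)/C=C\C(=O)C(=[N+]=[N-])C(=O)OC(C)(C)C
F3 | step 5 | tert-butyl (1R,5R,6R,7S)-5-methoxy-6-methyl-2-oxo-7-(3,4,5-trimethoxyphenyl)-8-oxabicyclo[3.2.1]oct-3-ene-1-carboxylate | C1=C[C@@]2(OC)O[C@@](C(=O)OC(C)(C)C)(C1=O)[C@H](c1cc(OC)c(OC)c(OC)c1)[C@H]2C
F4 | step 5 | tert-butyl (1R,5S,6R,7S)-3-iodo-5-methoxy-6-methyl-2-oxo-7-(3,4,5-trimethoxyphenyl)-8-oxabicyclo[3.2.1]oct-3-ene-1-carboxylate | IC1=C[C@@]2(OC)O[C@@](C(=O)OC(C)(C)C)(C1=O)[C@H](c1cc(OC)c(OC)c(OC)c1)[C@H]2C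
F5 | step 6 | tert-butyl (5S,6R,7S)-5-methoxy-6-methyl-3-(prop-2-en-1-yl)-7-(3,4,5-trimethoxyphenyl)-2,5-bis[(trimethylsilyl)oxy]cyclohepta-1,3-diene-1-carboxylate | C=CCC1=C[C@@](OC)(O[Si](C)(C)C)[C@H](C)[C@@H](c2cc(OC)c(OC)c(OC)c2)C(C(=O)OC(C)(C)C)=C1O[Si](C)(C)C
F6 | step 7 | (1S,6R,7S)-1-bromo-6-methyl-2,5-dioxo-3-(prop-2-en-1-yl)-7-(3,4,5-trimethoxyphenyl)cyclohept-3-ene-1-carboxylic acid | C=CCC1=CC(=O)[C@H](C)[C@@H](c2cc(OC)c(OC)c(OC)c2)[C@@](Br)(C(=O)O)C1=O
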